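## Retrosynthetic overview

1. Target ⇐ lactone α‑methylenation (C15=C17) and reagent‑controlled C3–C4 epoxidation of a 14‑membered, cis‑fused γ‑lactone diene‑diol.
2. Carbocycle ⇐ ring closure at C7–C8 by intramolecular Ni/Cr coupling of a 2‑triflyloxy‑1‑alkene with an aldehyde (sets C7).
3. C13–C14 ⇐ vinylogous Mukaiyama aldol that dearomatises a 4‑alkyl‑2‑silyloxyfuran (C13 and C14 relayed from C12); copper hydride reduction of the butenolide then sets C1 cis.
4. Key step: C8–C13 with C19 and C20 is cut out of 2,6‑dimethylphenol — hydrogenation to the meso ketone, enantioselective deprotonation that breaks its mirror symmetry (sets C12), ozonolytic ring scission.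
5. C2–C7 from geranyl acetate, lactone carbons from 4‑bromofuran‑2(5H)‑one (allyl Stille coupling); ring order: γ‑lactone (present from the start), 14‑membered carbocycle, oxirane.

Assumption: cembrane numbering is used for locants (C1 = lactone β‑carbon, C14 = lactone O–CH, C15/C16 = lactone α‑carbon/carbonyl, C17 and C19 = exocyclic CH2, C18 and C20 = methyls).

Assumption: the (S,S)‑lithium amide of step 2 is taken to give the (S)‑enol ether and the (S)‑sulfonamide ligand of step 13 the 7R carbinol; if either sense proves opposite, the antipodal reagent is used.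

## Route

Step 1
Reactants: 1 2,6‑dimethylphenol
Product: 2 cis‑2,6‑dimethylcyclohexanone (meso; 2R,6S)
Conditions: H2 (5 bar), Pd/C (5% Pd), cyclohexane, 140 °C; NaOMe (cat.), MeOH, 25 °C; cis isomer separated from the minor trans isomer on silica
Reagents that add atoms: none
Why: Heterogeneous arene hydrogenation on Pd stops at the ketone because the cyclohexenol tautomerises and the hindered ketone is reduced slowly, and NaOMe equilibration converts most of the material into the diequatorial cis isomer, a meso compound with a mirror plane through C=O.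

Step 2
Reactants: 2 cis‑2,6‑dimethylcyclohexanone
Product: 3 (6S)‑trimethyl[(2,6‑dimethylcyclohex‑1‑en‑1‑yl)oxy]silane
Conditions: (S,S)‑bis(1‑phenylethyl)amine, n‑BuLi, LiCl, Me3SiCl (internal quench), THF, −100 °C
Reagents that add atoms: chlorotrimethylsilane, C[Si](C)(C)Cl
Why: Enantioselective deprotonation with a chiral lithium amide (Simpkins–Koga type, internal silyl quench) removes one of the two enantiotopic axial α‑hydrogens of the meso ketone, so the untouched α‑carbon becomes the (S)‑configured C12 of the target (about 90% ee expected, the minor enantiomer being removed later as diastereomers formed in the reagent‑controlled steps 13 and 14).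

Step 3
Reactants: 3 (6S)‑silyl enol ether
Product: 4 (2S)‑2‑methyl‑6‑oxoheptanoic acid
Conditions: O3, CH2Cl2, −78 °C; Me2S, −78 → 25 °C; H2O
Reagents that add atoms: ozone, [O-][O+]=O
Why: Criegee ozonolysis of the electron‑rich tetrasubstituted silyl enol ether cleaves the ring C=C into a methyl ketone (C8) and a silyl ester that is hydrolysed on work‑up (C13), leaving the C12 centre untouched.

Step 4
Reactants: 4 (2S)‑2‑methyl‑6‑oxoheptanoic acid
Product: 6 (2S)‑N‑methoxy‑N,2‑dimethyl‑6‑oxoheptanamide, via acyl imidazole 5 (not isolated)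
Conditions: 1,1'‑carbonyldiimidazole, CH2Cl2, 0 → 25 °C; MeNH(OMe)·HCl, 25 °C
Reagents that add atoms: N,O‑dimethylhydroxylamine hydrochloride, CNOC.Cl
Why: Amide coupling through the acyl imidazole needs no added base, so the α‑stereocentre does not epimerise, and the Weinreb amide holds C13 at the aldehyde oxidation level through the next enolate step.

Step 5
Reactants: 6 Weinreb amide
Product: 8 (6S)‑7‑[methoxy(methyl)amino]‑6‑methyl‑7‑oxohept‑1‑en‑2‑yl trifluoromethanesulfonate, via lithium enolate 7 (not isolated)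
Conditions: LDA (1.05 equiv), THF, −78 °C; Comins' reagent, −78 → 0 °C
Reagents that add atoms: N‑(5‑chloropyridin‑2‑yl)‑1,1,1‑trifluoro‑N‑(trifluoromethylsulfonyl)methanesulfonamide (Comins' reagent), FC(F)(F)S(=O)(=O)N(c1ccc(Cl)cn1)S(=O)(=O)C(F)(F)F
Why: Kinetic deprotonation of the methyl ketone with LDA at −78 °C occurs at the methyl group (the amide α‑hydrogen is far less acidic) and O‑triflation fixes the terminal enol triflate that becomes C8=C19, the minor internal regioisomer being removed by chromatography.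

Step 6
Reactants: 8 vinyl triflate Weinreb amide
Product: 10 (6S)‑6‑methyl‑7‑oxohept‑1‑en‑2‑yl trifluoromethanesulfonate, via aluminium hemiaminal 9 (not isolated)
Conditions: i‑Bu2AlH (1.2 equiv), THF, −78 °C; aq. potassium sodium tartrate
Reagents that add atoms: none
Why: Weinreb amide reduction stops at the aldehyde because the chelated tetrahedral aluminium hemiaminal collapses only on work‑up, and the configurationally labile α‑methyl aldehyde is used at once.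

Step 7
Reactants: 11 geranyl acetate
Product: 13 (2E)‑6‑hydroxy‑3‑methylhex‑2‑en‑1‑yl acetate, via aldehyde 12 (not isolated)
Conditions: O3 (1.0 equiv), CH2Cl2/MeOH, −78 °C; NaBH4, −78 → 0 °C
Reagents that add atoms: ozone, [O-][O+]=O
Why: Ozonolysis is chemoselective for the electron‑rich isopropylidene double bond, the 2,3‑double bond being deactivated by the allylic acetate, and borohydride work‑up reduces the aldehyde to the primary alcohol (future C7).

Step 8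
Reactants: 14 4‑bromofuran‑2(5H)‑one
Product: 15 4‑(tributylstannyl)furan‑2(5H)‑one
Conditions: Bu3SnSnBu3 (1.1 equiv), Pd(PPh3)4 (5 mol%), toluene, 100 °C
Reagents that add atoms: hexabutyldistannane, CCCC[Sn](CCCC)(CCCC)[Sn](CCCC)(CCCC)CCCC
Why: Palladium‑catalysed stannylation (oxidative addition of zerovalent palladium to the β‑bromo enoate, Sn–Sn transmetalation, reductive elimination) converts the vinyl bromide into the vinylstannane.

Step 9
Reactants: 13 (2E)‑6‑hydroxy‑3‑methylhex‑2‑en‑1‑yl acetate; 15 4‑(tributylstannyl)furan‑2(5H)‑one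
Product: 16 4‑[(2E)‑6‑hydroxy‑3‑methylhex‑2‑en‑1‑yl]furan‑2(5H)‑one
Conditions: Pd2(dba)3 (3 mol%), LiCl (3 equiv), DMF, 40 °C
Reagents that add atoms: none
Why: Stille coupling of an allylic acetate runs through a π‑allylpalladium chloride that couples at its primary terminus, so the C1–C2 bond forms with the E geometry of the geraniol‑derived C3=C4 bond retained.

Step 10
Reactants: 16 4‑[(2E)‑6‑hydroxy‑3‑methylhex‑2‑en‑1‑yl]furan‑2(5H)‑one; 10 (6S)‑6‑methyl‑7‑oxohept‑1‑en‑2‑yl trifluoromethanesulfonate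
Product: 19 (5R)‑5‑[(1R,2S)‑1‑hydroxy‑2‑methyl‑6‑(trifluoromethanesulfonyloxy)hept‑6‑en‑1‑yl]‑4‑[(2E)‑6‑hydroxy‑3‑methylhex‑2‑en‑1‑yl]furan‑2(5H)‑one, via silyloxyfuran 17 (not isolated), via bis‑silyl ether 18 (not isolated)
Conditions: Me3SiOTf (2.2 equiv), Et3N (2.4 equiv), CH2Cl2, 0 °C; then 10, BF3·OEt2, −78 °C; aq. citric acid, THF, 0 °C
Reagents that add atoms: none
Why: Vinylogous Mukaiyama aldol reaction, in which the aromatic 2‑silyloxyfuran attacks the BF3‑activated aldehyde through C5 and is thereby converted into the butenolide; Felkin–Anh approach to the α‑methyl aldehyde sets 13R (syn to the C12 methyl) and the open transition state favoured with Lewis acids gives the threo C13/C14 pair (14R), with an expected ratio of roughly 4:1 at each centre and the isomers separated by chromatography.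

Step 11
Reactants: 19 butenolide diol
Product: 20 (4S,5R)‑5‑[(1R,2S)‑1‑hydroxy‑2‑methyl‑6‑(trifluoromethanesulfonyloxy)hept‑6‑en‑1‑yl]‑4‑[(2E)‑6‑hydroxy‑3‑methylhex‑2‑en‑1‑yl]dihydrofuran‑2(3H)‑one
Conditions: [(Ph3P)CuH]6 (0.5 equiv), H2O (5 equiv), THF/toluene, 25 °C
Reagents that add atoms: none
Why: Stryker conjugate reduction is selective for the electron‑poor butenolide C=C, and hydride adds to C1 from the face opposite the large C14 substituent, which places H‑1 and H‑14 cis (1S) as the target requires.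

Step 12
Reactants: 20 cis‑lactone diol
Product: 21 (4S,5R)‑5‑[(1R,2S)‑1‑hydroxy‑2‑methyl‑6‑(trifluoromethanesulfonyloxy)hept‑6‑en‑1‑yl]‑4‑[(2E)‑3‑methyl‑6‑oxohex‑2‑en‑1‑yl]dihydrofuran‑2(3H)‑one
Conditions: 2,2,6,6‑tetramethylpiperidin‑1‑oxyl (TEMPO, 10 mol%), PhI(OAc)2 (1.1 equiv), CH2Cl2, 25 °C
Reagents that add atoms: none
Why: Oxoammonium (TEMPO) oxidation is selective for the unhindered primary alcohol over the secondary C13 hydroxyl and touches neither the alkenes nor the vinyl triflate.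

Step 13
Reactants: 21 triflate aldehyde
Product: 22 (1S,3E,7R,12S,13R,14R)‑7,13‑dihydroxy‑17‑norcembra‑3,8(19)‑dien‑16,14‑olide (14‑membered ring cis‑fused to the γ‑lactone)
Conditions: CrCl2 (8 equiv), (S)‑N‑[2‑(4‑isopropyl‑4,5‑dihydrooxazol‑2‑yl)‑6‑methylphenyl]methanesulfonamide (8.8 equiv), Et3N (8.8 equiv), NiCl2 (0.5 equiv), THF/MeCN, 25 °C, syringe‑pump addition to 2 mM
Reagents that add atoms: none
Why: Intramolecular Nozaki–Hiyama–Kishi coupling, in which zerovalent nickel inserts into the vinyl triflate, the vinyl group passes to trivalent chromium and adds to the aldehyde to close the 14‑membered ring under high dilution, while the chiral sulfonamide on chromium selects the aldehyde face to give 7R.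

Step 14
Reactants: 22 macrocyclic diene‑diol
Product: 23 (1S,3R,4R,7R,12S,13R,14R)‑3,4‑epoxy‑7,13‑dihydroxy‑17‑norcembr‑8(19)‑en‑16,14‑olide
Conditions: 1,2:4,5‑di‑O‑isopropylidene‑β‑D‑erythro‑2,3‑hexodiulo‑2,6‑pyranose (30 mol%), Oxone (2KHSO5·KHSO4·K2SO4, 1.4 equiv), K2CO3, Bu4NHSO4, MeCN/CH2(OMe)2/aq. Na2B4O7–Na2EDTA, 0 °C
Reagents that add atoms: potassium peroxymonosulfate, [K+].[O-]S(=O)(=O)OO
Why: Shi epoxidation with the D‑fructose‑derived dioxirane attacks the only trisubstituted, most electron‑rich alkene through a spiro transition state and delivers the (3R,4R) epoxide of the E olefin under basic conditions that leave the allylic 1,1‑disubstituted alkene and the epoxy alcohol intact.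

Step 15
Reactants: 23 epoxy lactone
Product: 27 (1S,3R,4R,7R,12S,13R,14R)‑3,4‑epoxy‑7,13‑dihydroxycembra‑8(19),15(17)‑dien‑16,14‑olide (CNP0124069.1), via trilithium enolate 24 (not isolated), via Mannich base 25 (not isolated), via ammonium iodide 26 (not isolated)
Conditions: LDA (3.5 equiv), THF, −78 °C; CH2=NMe2+ I−, −78 → 0 °C; MeI, MeOH, 25 °C; NaHCO3, CH2Cl2/H2O, 25 °C
Reagents that add atoms: N,N‑dimethylmethyleneiminium iodide (Eschenmoser's salt), C=[N+](C)C.[I-]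
Why: Eschenmoser α‑methylenation, in which the lactone enolate (formed beside the two lithium alkoxides) undergoes a Mannich reaction with the iminium salt and quaternisation followed by E1cB loss of trimethylamine gives the exocyclic alkene without touching any stereocentre.

## Compound list

1 | 2,6‑dimethylphenol | Cc1cccc(C)c1O | starting material
2 | cis‑2,6‑dimethylcyclohexanone (meso, 2R,6S) | O=C1[C@H](C)CCC[C@@H]1C | intermediate
3 | (6S)‑trimethyl[(2,6‑dimethylcyclohex‑1‑en‑1‑yl)oxy]silane | C[C@H]1CCCC(C)=C1O[Si](C)(C)C | intermediate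
4 | (2S)‑2‑methyl‑6‑oxoheptanoic acid | C[C@@H](CCCC(C)=O)C(=O)O | intermediate
5 | (2S)‑1‑(1H‑imidazol‑1‑yl)‑2‑methylheptane‑1,6‑dione (not isolated) | C[C@@H](CCCC(C)=O)C(=O)n1ccnc1 | intermediate
6 | (2S)‑N‑methoxy‑N,2‑dimethyl‑6‑oxoheptanamide | C[C@@H](CCCC(C)=O)C(=O)N(C)OC | intermediate
7 | lithium (6S)‑7‑[methoxy(methyl)amino]‑6‑methyl‑7‑oxohept‑1‑en‑2‑olate (not isolated) | C[C@@H](CCCC(=C)[O-])C(=O)N(C)OC.[Li+] | intermediate
8 | (6S)‑7‑[methoxy(methyl)amino]‑6‑methyl‑7‑oxohept‑1‑en‑2‑yl trifluoromethanesulfonate | C[C@@H](CCCC(=C)OS(=O)(=O)C(F)(F)F)C(=O)N(C)OC | intermediate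
9 | diisobutylaluminium hemiaminal of 8 (O–Al, N(OMe)Me on the former carbonyl carbon; not isolated) | C[C@@H](CCCC(=C)OS(=O)(=O)C(F)(F)F)C(O[Al](CC(C)C)CC(C)C)N(C)OC | intermediate
10 | (6S)‑6‑methyl‑7‑oxohept‑1‑en‑2‑yl trifluoromethanesulfonate | C[C@@H](CCCC(=C)OS(=O)(=O)C(F)(F)F)C=O | intermediate
11 | geranyl acetate | CC(C)=CCC/C(C)=C/COC(C)=O | starting material
12 | (2E)‑3‑methyl‑6‑oxohex‑2‑en‑1‑yl acetate (not isolated) | O=CCC/C(C)=C/COC(C)=O | intermediate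
13 | (2E)‑6‑hydroxy‑3‑methylhex‑2‑en‑1‑yl acetate | OCCC/C(C)=C/COC(C)=O | intermediate
14 | 4‑bromofuran‑2(5H)‑one | O=C1C=C(Br)CO1 | starting material
15 | 4‑(tributylstannyl)furan‑2(5H)‑one | CCCC[Sn](CCCC)(CCCC)C1=CC(=O)OC1 | intermediate
16 | 4‑[(2E)‑6‑hydroxy‑3‑methylhex‑2‑en‑1‑yl]furan‑2(5H)‑one | OCCC/C(C)=C/CC1=CC(=O)OC1 | intermediate
17 | trimethyl[(4‑{(2E)‑3‑methyl‑6‑[(trimethylsilyl)oxy]hex‑2‑en‑1‑yl}furan‑2‑yl)oxy]silane (not isolated) | C[Si](C)(C)OCCC/C(C)=C/Cc1coc(O[Si](C)(C)C)c1 | intermediate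
18 | bis(trimethylsilyl) ether of 19 at the C13 and C7 oxygens (not isolated) | C=C(OS(=O)(=O)C(F)(F)F)CCC[C@H](C)[C@@H](O[Si](C)(C)C)[C@@H]1OC(=O)C=C1C/C=C(\C)CCCO[Si](C)(C)C | intermediate
19 | (5R)‑5‑[(1R,2S)‑1‑hydroxy‑2‑methyl‑6‑(trifluoromethanesulfonyloxy)hept‑6‑en‑1‑yl]‑4‑[(2E)‑6‑hydroxy‑3‑methylhex‑2‑en‑1‑yl]furan‑2(5H)‑one | C=C(OS(=O)(=O)C(F)(F)F)CCC[C@H](C)[C@@H](O)[C@@H]1OC(=O)C=C1C/C=C(\C)CCCO | intermediate
20 | (4S,5R)‑5‑[(1R,2S)‑1‑hydroxy‑2‑methyl‑6‑(trifluoromethanesulfonyloxy)hept‑6‑en‑1‑yl]‑4‑[(2E)‑6‑hydroxy‑3‑methylhex‑2‑en‑1‑yl]dihydrofuran‑2(3H)‑one | C=C(OS(=O)(=O)C(F)(F)F)CCC[C@H](C)[C@@H](O)[C@@H]1OC(=O)C[C@@H]1C/C=C(\C)CCCO | intermediate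
21 | (4S,5R)‑5‑[(1R,2S)‑1‑hydroxy‑2‑methyl‑6‑(trifluoromethanesulfonyloxy)hept‑6‑en‑1‑yl]‑4‑[(2E)‑3‑methyl‑6‑oxohex‑2‑en‑1‑yl]dihydrofuran‑2(3H)‑one | C=C(OS(=O)(=O)C(F)(F)F)CCC[C@H](C)[C@@H](O)[C@@H]1OC(=O)C[C@@H]1C/C=C(\C)CCC=O | intermediate
22 | (1S,3E,7R,12S,13R,14R)‑7,13‑dihydroxy‑17‑norcembra‑3,8(19)‑dien‑16,14‑olide | C=C1CCC[C@H](C)[C@@H](O)[C@@H]2OC(=O)C[C@@H]2C/C=C(\C)CC[C@H]1O | intermediate
23 | (1S,3R,4R,7R,12S,13R,14R)‑3,4‑epoxy‑7,13‑dihydroxy‑17‑norcembr‑8(19)‑en‑16,14‑olide | C=C1CCC[C@H](C)[C@@H](O)[C@@H]2OC(=O)C[C@@H]2C[C@H]2O[C@]2(C)CC[C@H]1O | intermediate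
24 | trilithium salt of 23 (C7 and C13 alkoxides, lactone enolate; not isolated) | C=C1CCC[C@H](C)[C@@H]([O-])[C@@H]2OC([O-])=C[C@@H]2C[C@H]2O[C@]2(C)CC[C@H]1[O-].[Li+].[Li+].[Li+] | intermediate
25 | 15‑[(dimethylamino)methyl] derivative of 23 (C15 epimers; not isolated) | C=C1CCC[C@H](C)[C@@H](O)[C@@H]2OC(=O)C(CN(C)C)[C@@H]2C[C@H]2O[C@]2(C)CC[C@H]1O | intermediate
26 | 15‑[(trimethylammonio)methyl] derivative of 23, iodide (not isolated) | C=C1CCC[C@H](C)[C@@H](O)[C@@H]2OC(=O)C(C[N+](C)(C)C)[C@@H]2C[C@H]2O[C@]2(C)CC[C@H]1O.[I-] | intermediate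
27 | (1S,3R,4R,7R,12S,13R,14R)‑3,4‑epoxy‑7,13‑dihydroxycembra‑8(19),15(17)‑dien‑16,14‑olide (CNP0124069.1) | C=C1CCC[C@H](C)[C@@H](O)[C@@H]2OC(=O)C(=C)[C@@H]2C[C@H]2O[C@]2(C)CC[C@H]1O | target

## Step count and risks

Total step count: 15. Longest linear sequence: 12 (steps 1–6, then 10–15).

**Step 10 (aldol stereotriad).** The relay from C12 rests on a small methyl versus methylene Felkin bias and a moderate threo preference, so the wanted isomer may be only a modest majority. The fallback makes this bond the ring‑closing bond and sets C7 beforehand. It sets out from 16 and 8 and comes back to the route at 22. Compound 16 is oxidised with TEMPO and PhI(OAc)2 to 4‑[(2E)‑3‑methyl‑6‑oxohex‑2‑en‑1‑yl]furan‑2(5H)‑one F1. F1 is joined to 8 by an intermolecular Ni/Cr coupling under the same sulfonamide ligand to give (2S,7R,10E)‑7‑hydroxy‑N‑methoxy‑N,2,10‑trimethyl‑6‑methylidene‑12‑(5‑oxo‑2,5‑dihydrofuran‑3‑yl)dodec‑10‑enamide F2. t‑BuMe2SiOTf and Et3N convert it into (2S,7R,10E)‑7‑[(tert‑butyldimethylsilyl)oxy]‑12‑{5‑[(tert‑butyldimethylsilyl)oxy]furan‑3‑yl}‑N‑methoxy‑N,2,10‑trimethyl‑6‑methylidenedodec‑10‑enamide F3. i‑Bu2AlH at −78 °C gives (2S,7R,10E)‑7‑[(tert‑butyldimethylsilyl)oxy]‑12‑{5‑[(tert‑butyldimethylsilyl)oxy]furan‑3‑yl}‑2,10‑dimethyl‑6‑methylidenedodec‑10‑enal F4. BF3·OEt2 at 1 mM then closes the ring, the tether limiting the faces the furan can reach, to (3E,7R,12S,13R,14R)‑7‑[(tert‑butyldimethylsilyl)oxy]‑13‑hydroxy‑17‑norcembra‑1(15),3,8(19)‑trien‑16,14‑olide F5. HF·pyridine gives (3E,7R,12S,13R,14R)‑7,13‑dihydroxy‑17‑norcembra‑1(15),3,8(19)‑trien‑16,14‑olide F6, and [(Ph3P)CuH]6 reduction from the outer face of the bicycle gives 22.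

**Step 13 (Ni/Cr ring closure).** Ligand control inside a macrocyclic transition state is the least certain stereochemical event, and a C7 epimer mixture is possible. The fallback sets C7 by reduction instead of by C–C bond formation. It sets out from 22 obtained as a C7 epimer mixture and comes back at 22. MnO2 in CH2Cl2 oxidises only the allylic alcohol to (1S,3E,12S,13R,14R)‑13‑hydroxy‑7‑oxo‑17‑norcembra‑3,8(19)‑dien‑16,14‑olide F7. Reduction with catecholborane and (S)‑1‑methyl‑3,3‑diphenyltetrahydro‑1H,3H‑pyrrolo[1,2‑c][1,3,2]oxazaborole (20 mol%) at −78 °C, with the alkenyl group as the large substituent, gives the 7R alcohol 22.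

**Step 14 (epoxidation in the macrocycle).** The ring conformation may expose the wrong face of C3=C4 to the dioxirane. The fallback epoxidises before ring closure, where only the reagent decides. It sets out from 20 and comes back at 23. The same ketone/Oxone system converts acyclic 20 into (4S,5R)‑5‑[(1R,2S)‑1‑hydroxy‑2‑methyl‑6‑(trifluoromethanesulfonyloxy)hept‑6‑en‑1‑yl]‑4‑{[(2R,3R)‑3‑(3‑hydroxypropyl)‑3‑methyloxiran‑2‑yl]methyl}dihydrofuran‑2(3H)‑one F8. TEMPO and PhI(OAc)2 buffered with NaHCO3 (to keep the epoxy alcohol from cyclising) give the aldehyde (4S,5R)‑5‑[(1R,2S)‑1‑hydroxy‑2‑methyl‑6‑(trifluoromethanesulfonyloxy)hept‑6‑en‑1‑yl]‑4‑{[(2R,3R)‑3‑methyl‑3‑(3‑oxopropyl)oxiran‑2‑yl]methyl}dihydrofuran‑2(3H)‑one F9. The Ni/Cr ring closure of step 13 then gives 23.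

## Further compounds

F1 | step 10 | 4‑[(2E)‑3‑methyl‑6‑oxohex‑2‑en‑1‑yl]furan‑2(5H)‑one | O=CCC/C(C)=C/CC1=CC(=O)OC1
F2 | step 10 | (2S,7R,10E)‑7‑hydroxy‑N‑methoxy‑N,2,10‑trimethyl‑6‑methylidene‑12‑(5‑oxo‑2,5‑dihydrofuran‑3‑yl)dodec‑10‑enamide | C=C(CCC[C@H](C)C(=O)N(C)OC)[C@H](O)CC/C(C)=C/CC1=CC(=O)OC1
F3 | step 10 | (2S,7R,10E)‑7‑[(tert‑butyldimethylsilyl)oxy]‑12‑{5‑[(tert‑butyldimethylsilyl)oxy]furan‑3‑yl}‑N‑methoxy‑N,2,10‑trimethyl‑6‑methylidenedodec‑10‑enamide | C=C(CCC[C@H](C)C(=O)N(C)OC)[C@H](O[Si](C)(C)C(C)(C)C)CC/C(C)=C/Cc1coc(O[Si](C)(C)C(C)(C)C)c1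
F4 | step 10 | (2S,7R,10E)‑7‑[(tert‑butyldimethylsilyl)oxy]‑12‑{5‑[(tert‑butyldimethylsilyl)oxy]furan‑3‑yl}‑2,10‑dimethyl‑6‑methylidenedodec‑10‑enal | C=C(CCC[C@H](C)C=O)[C@H](O[Si](C)(C)C(C)(C)C)CC/C(C)=C/Cc1coc(O[Si](C)(C)C(C)(C)C)c1
F5 | step 10 | (3E,7R,12S,13R,14R)‑7‑[(tert‑butyldimethylsilyl)oxy]‑13‑hydroxy‑17‑norcembra‑1(15),3,8(19)‑trien‑16,14‑olide | C=C1CCC[C@H](C)[C@@H](O)[C@@H]2OC(=O)C=C2C/C=C(\C)CC[C@H]1O[Si](C)(C)C(C)(C)C
F6 | step 10 | (3E,7R,12S,13R,14R)‑7,13‑dihydroxy‑17‑norcembra‑1(15),3,8(19)‑trien‑16,14‑olide | C=C1CCC[C@H](C)[C@@H](O)[C@@H]2OC(=O)C=C2C/C=C(\C)CC[C@H]1O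
F7 | step 13 | (1S,3E,12S,13R,14R)‑13‑hydroxy‑7‑oxo‑17‑norcembra‑3,8(19)‑dien‑16,14‑olide | C=C1CCC[C@H](C)[C@@H](O)[C@@H]2OC(=O)C[C@@H]2C/C=C(\C)CCC1=O
F8 | step 14 | (4S,5R)‑5‑[(1R,2S)‑1‑hydroxy‑2‑methyl‑6‑(trifluoromethanesulfonyloxy)hept‑6‑en‑1‑yl]‑4‑{[(2R,3R)‑3‑(3‑hydroxypropyl)‑3‑methyloxiran‑2‑yl]methyl}dihydrofuran‑2(3H)‑one | C=C(OS(=O)(=O)C(F)(F)F)CCC[C@H](C)[C@@H](O)[C@@H]1OC(=O)C[C@@H]1C[C@H]1O[C@]1(C)CCCO
F9 | step 14 | (4S,5R)‑5‑[(1R,2S)‑1‑hydroxy‑2‑methyl‑6‑(trifluoromethanesulfonyloxy)hept‑6‑en‑1‑yl]‑4‑{[(2R,3R)‑3‑methyl‑3‑(3‑oxopropyl)oxiran‑2‑yl]methyl}dihydrofuran‑2(3H)‑one | C=C(OS(=O)(=O)C(F)(F)F)CCC[C@H](C)[C@@H](O)[C@@H]1OC(=O)C[C@@H]1C[C@H]1O[C@]1(C)CCC=O
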